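Begin with what cannot happen: a flask cannot begin more chains than it has J, for J -> L and then D + L -> Z + Q starts one chain per J. Call the J charge, loading times [D], the chain ceiling; in the asked flask it is 0.0816 mM. Divide the D reacted by this ceiling to get a floor under the average chain.

| flask | D | G | J | remark | time |
|---|---|---|---|---|---|
| south-east | 24 mM | 0.24 mM | 0.48 mol% | run made earlier |  |
| north | 24 mM | 0.24 mM | 0.75 mol% | run made earlier |  |
| west | 12 mM | 0.24 mM | 0.34 mol% | run made earlier |  |
| flask | 24 mM | 0.240 mM | 0.34 mol% |  | 15 h |

- south-east (time / h: Q / %, D / %): 1.00: 0, 101.0; 2.00: 0, 99.1; 3.00: 1.1, 97.5; 6.00: 7.3, 92.6; 12.0: 22.3, 75.2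
- north (time / h: Q / %, D / %): 1.00: 0, 98.9; 2.00: 0.7, 100.2; 3.00: 2.3, 97.4; 6.00: 11.3, 89.1; 12.0: 34.0, 65.5
- west (time / h: Q / %, D / %): 2.50: 2.1, 101.2; 5.00: 1.9, 100.5; 8.00: 3.2, 97.0; 10.0: 4.9, 95.0; 12.0: 8.1, 91.8

(each reading ± 1 percentage point)

- average number of monomer units in a chain (chains begun, living or dead) at 15 h
- part of the D that has reacted at 15 h

- the average divides the monomer in chains by the number of chains begun, living and dead together
- reactions considered so far: D + L -> Z + Q; D + Z -> Q + Z; Z + G -> X; J -> L
- the earlier runs do not show the number of chains; that part of a forecast is a guess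

Now look at the south-east run, where two numbers seem to clash. Its [G] of 0.24 mM is 2.08 times its J charge of 0.115 mM, enough to stop every chain, yet Q reads 22.3% at 12.0 h, which puts the floor at 46.5 units per chain.

To clear this, divide the rate of D + Z by the rate of Z + G. [Z] and time cancel, leaving a ratio of constants times [D]/[G], the kinetic chain length, and in the asked flask [D]/[G] starts at 100. So G competes with D for Z, and in the south-east run an excess of G over the J charge stands beside that floor.

The forecast gives 150 units and 23% reacted: “Assuming about half of J has decomposed, dp is near 150, which is a guess.” By my reckoning, its conversion sets the floor at 67.6, and its chain length stands above that.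

The flask gives 144 units and 23.1% reacted.

    D + L → Z + Q (k = 22.7 M⁻¹ h⁻¹)
    D + Z → Q + Z, rate k2*[Z]*[D] (k = 1860 M⁻¹ h⁻¹)
    Z + G → X (k = 799 M⁻¹ h⁻¹)
    J → L (k = 0.0505 h⁻¹)

At 15.0 h this flask still holds 47% of its J, and its floor from the ceiling is 68.1. Read at 2.5 d, the same flask has 4.8% of its J left and 57.7% reacted, so the ceiling gives a floor of 170, and the chain average stands at 181.

(The numbers in the tables were computed for substances that don't exist, noise included.)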